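**Plan**

1. Retrosynthesis: after the two phenols are unmasked (MOM ethers), the chromanone is cut at O1–C8a and C4–C4a together. This gives ring A as an aryne (C4a≡C8a) and the O1–C2–C3–C4 chain as an (S)-β-silyloxy morpholine amide that carries ring B. The aryne precursor is then cut at C8–CH2 (Negishi coupling) into an iodoarene and (S)-lavandulyl iodide.
2. Enabling feature: ring A is an ortho-oxygenated aryl ketone whose C4a lies next to the C5 methoxy group. In the corresponding 3-alkoxyaryne this group steers an oxygen nucleophile to C8a and puts the carbanion on C4a, six atoms from the amide carbonyl.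
3. Forward order: lavandulyl iodide (steps 1–4); ring A arene by two carbamate-directed lithiations around a Negishi coupling, then the ortho-silylaryl triflate (steps 5–10); ring B hydroxy amide (steps 11–14); ring C is closed last (step 15), then deprotection (step 16).
4. Stereochemistry: the side-chain centre comes from an Evans auxiliary (deconjugative prenylation, step 2); C2 comes from an asymmetric transfer hydrogenation (step 13). No bond at either centre is broken afterwards.

Key step: step 15

Remark on the chemistry: both phenols of the target are carried as methoxymethyl ethers, and step 5 is a statistical monoacylation of a cheap symmetric diol, run with the diol in excess and the unreacted diol recovered.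

**Route**

Step 1
Reactants: 1 (S)-4-benzyloxazolidin-2-one; 2 3-methylbut-2-enoyl chloride
Product: 4 (4S)-4-benzyl-3-(3-methylbut-2-enoyl)oxazolidin-2-one, via lithium oxazolidinide 3 (not isolated)
Conditions: n-BuLi, THF, −78 °C; then 2, −78 → 0 °C
Reagents that add atoms: none
Why: N-acylation of the lithiated Evans auxiliary with an acid chloride is standard, and the low temperature avoids deconjugation of the enoyl group.

Step 2
Reactants: 4; 5 1-bromo-3-methylbut-2-ene (prenyl bromide)
Product: 7 (4S)-4-benzyl-3-[(2S)-5-methyl-2-(prop-1-en-2-yl)hex-4-enoyl]oxazolidin-2-one, via sodium dienolate 6 (not isolated)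
Conditions: NaN(SiMe3)2, THF, −78 °C; then 5, −78 → −40 °C; AcOH quench at −78 °C
Reagents that add atoms: none
Why: Evans asymmetric alkylation in its deconjugative form: γ-deprotonation of the s-cis enoyl imide gives the chelated (Z)-dienolate, which should be alkylated at the α-carbon from the face opposite the benzyl group and so set the (2S) centre next to the new isopropenyl group.

Step 3
Reactants: 7
Product: 8 (2S)-5-methyl-2-(prop-1-en-2-yl)hex-4-en-1-ol ((S)-lavandulol)
Conditions: LiBH4, MeOH (1 equiv), Et2O, 0 °C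
Reagents that add atoms: none
Why: Reductive cleavage of the N-acyl oxazolidinone with LiBH4 gives the primary alcohol and returns the auxiliary, under conditions too weakly basic to epimerise the centre or move the β,γ-alkene into conjugation.

Step 4
Reactants: 8
Product: 9 (3S)-3-(iodomethyl)-2,6-dimethylhepta-1,5-diene
Conditions: I2, PPh3, imidazole, CH2Cl2, 0 °C → rt
Reagents that add atoms: iodine, II
Why: Appel-type iodination of a primary alcohol proceeds at the CH2 group only and leaves the neighbouring stereocentre and both alkenes untouched.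

Step 5
Reactants: 10 5-methoxybenzene-1,3-diol
Product: 11 3-hydroxy-5-methoxyphenyl N-(propan-2-yl)carbamate
Conditions: iPrNCO (0.9 equiv), Et3N (cat.), CH2Cl2, 0 °C → rt; 10 in excess
Reagents that add atoms: isopropyl isocyanate, CC(C)N=C=O
Why: Amine-catalysed addition of a phenol to an isocyanate (carbamoylation), run as a statistical monofunctionalisation of the symmetric diol, with the bis-carbamate and unreacted diol removed by chromatography.

Step 6
Reactants: 11
Product: 12 3-methoxy-5-(methoxymethoxy)phenyl N-(propan-2-yl)carbamate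
Conditions: MOMCl, iPr2NEt, CH2Cl2, 0 °C → rt
Reagents that add atoms: chloromethyl methyl ether, COCCl
Why: Standard O-alkylation of the remaining phenol to the MOM ether, which serves both as protecting group for the later 7-OH and as second directing group.

Step 7
Reactants: 12
Product: 16 2-iodo-5-methoxy-3-(methoxymethoxy)phenyl N-(propan-2-yl)carbamate, via N-silyl carbamate 13 (not isolated), via aryllithium 14 (not isolated), via N-silyl iodide 15 (not isolated)
Conditions: TBSOTf, TMEDA, Et2O, 0 °C → rt; n-BuLi, TMEDA, −78 °C; I2, THF, −78 °C → rt; aq. Na2S2O3/NaHSO4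
Reagents that add atoms: iodine, II
Why: Directed ortho-metalation of a secondary aryl carbamate after in situ N-silylation: the position flanked by the carbamate and the OMOM group, the two strongest directing groups, should be lithiated in preference to the one between carbamate and OMe, and iodine quench marks the later C8.

Step 8
Reactants: 9; 16
Product: 18 5-methoxy-3-(methoxymethoxy)-2-[(2R)-5-methyl-2-(prop-1-en-2-yl)hex-4-en-1-yl]phenyl N-(propan-2-yl)carbamate, via lavandulylzinc iodide 17 (not isolated)
Conditions: Zn dust, LiCl, THF, 40 °C (9 → 17); then 16, Pd(OAc)2 (cat.), SPhos, THF, 50 °C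
Reagents that add atoms: none
Why: Negishi cross-coupling of a primary alkylzinc iodide with an aryl iodide (oxidative addition to zerovalent palladium, transmetalation, reductive elimination favoured over β-hydride elimination by the biaryl phosphine); the centre is β to zinc and is not touched, and its descriptor changes from S to R only through the priority rules.

Step 9
Reactants: 18
Product: 22 3-methoxy-5-(methoxymethoxy)-6-[(2R)-5-methyl-2-(prop-1-en-2-yl)hex-4-en-1-yl]-2-(trimethylsilyl)phenyl N-(propan-2-yl)carbamate, via N-silyl carbamate 19 (not isolated), via aryllithium 20 (not isolated), via N-silyl arylsilane 21 (not isolated)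
Conditions: TBSOTf, TMEDA, Et2O, 0 °C → rt; n-BuLi, TMEDA, −78 °C; Me3SiCl, −78 °C → rt; aq. NaHSO4
Reagents that add atoms: chlorotrimethylsilane, C[Si](C)(C)Cl
Why: Second directed ortho-metalation: the only free position ortho to the carbamate lies between it and the methoxy group (the later C4a), so silylation there should be regioselective, and at −78 °C ring lithiation should outrun benzylic or allylic deprotonation.

Step 10
Reactants: 22
Product: 24 3-methoxy-5-(methoxymethoxy)-6-[(2R)-5-methyl-2-(prop-1-en-2-yl)hex-4-en-1-yl]-2-(trimethylsilyl)phenyl trifluoromethanesulfonate, via silylphenol 23 (not isolated)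
Conditions: Et2NH, DBU, MeCN, 40 °C; then PhNTf2, rt
Reagents that add atoms: N-phenylbis(trifluoromethanesulfonimide), O=S(=O)(N(c1ccccc1)S(=O)(=O)C(F)(F)F)C(F)(F)F
Why: Base-induced E1cB cleavage of the secondary carbamate (the isocyanate is scavenged by Et2NH as a urea) and triflation of the phenoxide in the same pot give the ortho-silylaryl triflate, a Kobayashi-type aryne precursor.

Step 11
Reactants: 25 methyl 2-hydroxy-4-methoxybenzoate
Product: 26 methyl 4-methoxy-2-(methoxymethoxy)benzoate
Conditions: MOMCl, iPr2NEt, DMAP (cat.), CH2Cl2, 40 °C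
Reagents that add atoms: chloromethyl methyl ether, COCCl
Why: Standard MOM protection of the hydrogen-bonded salicylate phenol, which becomes the 2'-OH of ring B.

Step 12
Reactants: 26; 27 4-acetylmorpholine
Product: 29 1-[4-methoxy-2-(methoxymethoxy)phenyl]-3-(morpholin-4-yl)propane-1,3-dione, via lithium enolate 28 (not isolated)
Conditions: LiN(iPr)2 (2.2 equiv), 27 (2.2 equiv), THF, −78 °C; then 26, −78 → 0 °C; aq. NH4Cl
Reagents that add atoms: none
Why: Crossed Claisen condensation of an amide enolate with a non-enolisable aryl ester, driven by deprotonation of the β-keto amide by the second equivalent of enolate.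

Step 13
Reactants: 29
Product: 30 (3S)-3-hydroxy-3-[4-methoxy-2-(methoxymethoxy)phenyl]-1-(morpholin-4-yl)propan-1-one
Conditions: RuCl[(S,S)-TsDPEN](p-cymene) (cat.), HCO2Na, H2O/MeOH, 40 °C
Reagents that add atoms: none
Why: Noyori–Ikariya asymmetric transfer hydrogenation of an aryl β-keto amide: with the (S,S)-ligand, hydride delivery to the face fixed by the CH–π contact of the aryl group with the η6-arene should give the (S)-carbinol (the later C2), and the near-neutral formate medium spares the electron-rich benzylic alcohol.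

Step 14
Reactants: 30
Product: 31 (3S)-3-[4-methoxy-2-(methoxymethoxy)phenyl]-1-(morpholin-4-yl)-3-[(trimethylsilyl)oxy]propan-1-one
Conditions: Me3SiCl, imidazole, CH2Cl2, 0 °C; used without chromatography
Reagents that add atoms: chlorotrimethylsilane, C[Si](C)(C)Cl
Why: Routine O-silylation, which turns the alcohol into a proton-free, fluoride-labile source of the alkoxide for the next step.

Step 15
Reactants: 24; 31
Product: 36 (2S)-5-methoxy-2-[4-methoxy-2-(methoxymethoxy)phenyl]-7-(methoxymethoxy)-8-[(2R)-5-methyl-2-(prop-1-en-2-yl)hex-4-en-1-yl]-2,3-dihydro-4H-chromen-4-one, via aryne 32 (not isolated), via potassium alkoxide 33 (not isolated), via aryl potassium 34 (not isolated), via potassium hemiaminal alkoxide 35 (not isolated)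
Conditions: 31 (1.5 equiv), KF, 18-crown-6, THF, 0 °C; 24 added slowly, 0 °C → rt; then aq. NH4Cl, 0 °C
Reagents that add atoms: none
Why: Proposed new method: fluoride cleaves the O–SiMe3 bond of 31 to alkoxide 33 and turns 24 into aryne 32; 33 adds through oxygen to C8a, the aryl carbanion 34 formed at C4a attacks the morpholine amide carbonyl, and the tetrahedral adduct 35 collapses to the ketone only on buffered work-up. The closest known reaction type is the tandem addition and intramolecular acyl substitution of salicylate phenoxides on arynes to give xanthones, together with aryne insertions into amide C–N bonds; new here is an aliphatic β-oxido amide as the four-atom partner. Ring C closes by 6-exo-trig addition of the C4a carbanion to C4, after the intermolecular O1–C8a bond has formed. No stereocentre of the product is made here: C2 is carried in from 30 with none of its bonds broken, and the amide is chosen because 35 releases no alkoxide base that could open the flavanone by retro-oxa-Michael reaction and racemise C2. The step needs attack at C8a rather than C4a and acyl trapping before protonation; the C5 methoxy group (inductive distortion of the aryne, carbanion ortho to OMe) should secure the first, and the aprotic medium with the silyl ether as alkoxide source the second. Slow addition of 24 to an excess of 33 is meant to outrun the intramolecular ene reaction of the aryne with the side-chain isopropenyl group.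

Step 16
Reactants: 36
Product: 37 (2S)-7-hydroxy-2-(2-hydroxy-4-methoxyphenyl)-5-methoxy-8-[(2R)-5-methyl-2-(prop-1-en-2-yl)hex-4-en-1-yl]-2,3-dihydro-4H-chromen-4-one (target)
Conditions: 3 M aq. HCl, MeOH, 45 °C, short contact time
Reagents that add atoms: none
Why: Acid-catalysed acetal exchange with methanol cleaves both aryl MOM ethers; dilute acid and moderate temperature are chosen because the flavanone centre is base-labile but acid-tolerant, and to spare the side-chain alkenes.

**Compound list**

1 | (S)-4-benzyloxazolidin-2-one | O=C1OC[C@H](Cc2ccccc2)N1 | starting material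
2 | 3-methylbut-2-enoyl chloride | CC(C)=CC(=O)Cl | starting material
3 | lithium (4S)-4-benzyl-2-oxooxazolidin-3-ide | O=C1OC[C@H](Cc2ccccc2)[N-]1.[Li+] | intermediate
4 | (4S)-4-benzyl-3-(3-methylbut-2-enoyl)oxazolidin-2-one | CC(C)=CC(=O)N1C(=O)OC[C@@H]1Cc1ccccc1 | intermediate
5 | 1-bromo-3-methylbut-2-ene | CC(C)=CCBr | starting material
6 | sodium (1Z)-1-[(4S)-4-benzyl-2-oxooxazolidin-3-yl]-3-methylbuta-1,3-dien-1-olate | C=C(C)/C=C(\[O-])N1C(=O)OC[C@@H]1Cc1ccccc1.[Na+] | intermediate
7 | (4S)-4-benzyl-3-[(2S)-5-methyl-2-(prop-1-en-2-yl)hex-4-enoyl]oxazolidin-2-one | C=C(C)[C@H](CC=C(C)C)C(=O)N1C(=O)OC[C@@H]1Cc1ccccc1 | intermediate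
8 | (2S)-5-methyl-2-(prop-1-en-2-yl)hex-4-en-1-ol | C=C(C)[C@H](CC=C(C)C)CO | intermediate
9 | (3S)-3-(iodomethyl)-2,6-dimethylhepta-1,5-diene | C=C(C)[C@H](CC=C(C)C)CI | intermediate
10 | 5-methoxybenzene-1,3-diol | COc1cc(O)cc(O)c1 | starting material
11 | 3-hydroxy-5-methoxyphenyl N-(propan-2-yl)carbamate | COc1cc(O)cc(OC(=O)NC(C)C)c1 | intermediate
12 | 3-methoxy-5-(methoxymethoxy)phenyl N-(propan-2-yl)carbamate | COCOc1cc(OC)cc(OC(=O)NC(C)C)c1 | intermediate
13 | 3-methoxy-5-(methoxymethoxy)phenyl N-(tert-butyldimethylsilyl)-N-(propan-2-yl)carbamate | COCOc1cc(OC)cc(OC(=O)N(C(C)C)[Si](C)(C)C(C)(C)C)c1 | intermediate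
14 | 2-lithio derivative of 13 (lithium between carbamate and OMOM) | COCOc1cc(OC)cc(OC(=O)N(C(C)C)[Si](C)(C)C(C)(C)C)c1[Li] | intermediate
15 | 2-iodo-5-methoxy-3-(methoxymethoxy)phenyl N-(tert-butyldimethylsilyl)-N-(propan-2-yl)carbamate | COCOc1cc(OC)cc(OC(=O)N(C(C)C)[Si](C)(C)C(C)(C)C)c1I | intermediate
16 | 2-iodo-5-methoxy-3-(methoxymethoxy)phenyl N-(propan-2-yl)carbamate | COCOc1cc(OC)cc(OC(=O)NC(C)C)c1I | intermediate
17 | [(2S)-5-methyl-2-(prop-1-en-2-yl)hex-4-en-1-yl]zinc iodide | C=C(C)[C@H](CC=C(C)C)C[Zn]I | intermediate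
18 | 5-methoxy-3-(methoxymethoxy)-2-[(2R)-5-methyl-2-(prop-1-en-2-yl)hex-4-en-1-yl]phenyl N-(propan-2-yl)carbamate | C=C(C)[C@H](CC=C(C)C)Cc1c(OCOC)cc(OC)cc1OC(=O)NC(C)C | intermediate
19 | N-(tert-butyldimethylsilyl) derivative of 18 | C=C(C)[C@H](CC=C(C)C)Cc1c(OCOC)cc(OC)cc1OC(=O)N(C(C)C)[Si](C)(C)C(C)(C)C | intermediate
20 | 6-lithio derivative of 19 (lithium between carbamate and OMe) | C=C(C)[C@H](CC=C(C)C)Cc1c(OCOC)cc(OC)c([Li])c1OC(=O)N(C(C)C)[Si](C)(C)C(C)(C)C | intermediate
21 | N-(tert-butyldimethylsilyl) derivative of 22 | C=C(C)[C@H](CC=C(C)C)Cc1c(OCOC)cc(OC)c([Si](C)(C)C)c1OC(=O)N(C(C)C)[Si](C)(C)C(C)(C)C | intermediate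
22 | 3-methoxy-5-(methoxymethoxy)-6-[(2R)-5-methyl-2-(prop-1-en-2-yl)hex-4-en-1-yl]-2-(trimethylsilyl)phenyl N-(propan-2-yl)carbamate | C=C(C)[C@H](CC=C(C)C)Cc1c(OCOC)cc(OC)c([Si](C)(C)C)c1OC(=O)NC(C)C | intermediate
23 | 3-methoxy-5-(methoxymethoxy)-6-[(2R)-5-methyl-2-(prop-1-en-2-yl)hex-4-en-1-yl]-2-(trimethylsilyl)phenol | C=C(C)[C@H](CC=C(C)C)Cc1c(OCOC)cc(OC)c([Si](C)(C)C)c1O | intermediate
24 | 3-methoxy-5-(methoxymethoxy)-6-[(2R)-5-methyl-2-(prop-1-en-2-yl)hex-4-en-1-yl]-2-(trimethylsilyl)phenyl trifluoromethanesulfonate | C=C(C)[C@H](CC=C(C)C)Cc1c(OCOC)cc(OC)c([Si](C)(C)C)c1OS(=O)(=O)C(F)(F)F | intermediate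
25 | methyl 2-hydroxy-4-methoxybenzoate | COC(=O)c1ccc(OC)cc1O | starting material
26 | methyl 4-methoxy-2-(methoxymethoxy)benzoate | COCOc1cc(OC)ccc1C(=O)OC | intermediate
27 | 4-acetylmorpholine | CC(=O)N1CCOCC1 | starting material
28 | lithium 1-(morpholin-4-yl)ethen-1-olate | C=C([O-])N1CCOCC1.[Li+] | intermediate
29 | 1-[4-methoxy-2-(methoxymethoxy)phenyl]-3-(morpholin-4-yl)propane-1,3-dione | COCOc1cc(OC)ccc1C(=O)CC(=O)N1CCOCC1 | intermediate
30 | (3S)-3-hydroxy-3-[4-methoxy-2-(methoxymethoxy)phenyl]-1-(morpholin-4-yl)propan-1-one | O[C@H](c1ccc(OC)cc1OCOC)CC(=O)N1CCOCC1 | intermediate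
31 | (3S)-3-[4-methoxy-2-(methoxymethoxy)phenyl]-1-(morpholin-4-yl)-3-[(trimethylsilyl)oxy]propan-1-one | C[Si](C)(C)O[C@H](c1ccc(OC)cc1OCOC)CC(=O)N1CCOCC1 | intermediate
32 | 3-methoxy-5-(methoxymethoxy)-6-[(2R)-5-methyl-2-(prop-1-en-2-yl)hex-4-en-1-yl]benzyne (1,2-didehydrobenzene) | C=C(C)[C@H](CC=C(C)C)CC1=C(OCOC)C=C(OC)C#C1 | intermediate
33 | potassium (1S)-1-[4-methoxy-2-(methoxymethoxy)phenyl]-3-(morpholin-4-yl)-3-oxopropan-1-olate | [O-][C@H](c1ccc(OC)cc1OCOC)CC(=O)N1CCOCC1.[K+] | intermediate
34 | aryl potassium adduct: carbanion at the later C4a, ortho to the new aryl ether and to OMe | C=C(C)[C@H](CC=C(C)C)Cc1c(OCOC)cc(OC)[c-]c1O[C@H](c1ccc(OC)cc1OCOC)CC(=O)N1CCOCC1.[K+] | intermediate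
35 | potassium (2S)-5-methoxy-2-[4-methoxy-2-(methoxymethoxy)phenyl]-7-(methoxymethoxy)-8-[(2R)-5-methyl-2-(prop-1-en-2-yl)hex-4-en-1-yl]-4-(morpholin-4-yl)chroman-4-olate (either configuration at C4) | C=C(C)[C@H](CC=C(C)C)Cc1c(OCOC)cc(OC)c2c1O[C@H](c1ccc(OC)cc1OCOC)CC2([O-])N1CCOCC1.[K+] | intermediate
36 | (2S)-5-methoxy-2-[4-methoxy-2-(methoxymethoxy)phenyl]-7-(methoxymethoxy)-8-[(2R)-5-methyl-2-(prop-1-en-2-yl)hex-4-en-1-yl]-2,3-dihydro-4H-chromen-4-one | C=C(C)[C@H](CC=C(C)C)Cc1c(OCOC)cc(OC)c2c1O[C@H](c1ccc(OC)cc1OCOC)CC2=O | intermediate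
37 | (2S)-7-hydroxy-2-(2-hydroxy-4-methoxyphenyl)-5-methoxy-8-[(2R)-5-methyl-2-(prop-1-en-2-yl)hex-4-en-1-yl]-2,3-dihydro-4H-chromen-4-one | C=C(C)[C@H](CC=C(C)C)Cc1c(O)cc(OC)c2c1O[C@H](c1ccc(OC)cc1O)CC2=O | target

**Summary**

Total step count: 16. Longest linear sequence: 9 steps (steps 1, 2, 3, 4, 8, 9, 10, 15, 16).

Three steps most likely to fail:

1. Step 15 (proposed new method). The aryne may be consumed by an intramolecular ene reaction with the isopropenyl group of the side chain before the alkoxide reaches it. The alkoxide may add at the wrong aryne carbon. The aryl carbanion may be quenched by proton transfer before it closes ring C. Fallback by known chemistry, from 18 back to 36: the lithiation of step 9 (via 19 and 20) would be quenched with N-methoxy-N-methylacetamide to give the N-silyl ortho-acetyl carbamate F1, which loses the N-silyl group on aqueous work-up to give the ortho-acetyl carbamate F2. Cleavage of the carbamate (Et2NH, DBU, MeCN) would give the 2-hydroxyacetophenone F3. Condensation with N,N-dimethylformamide dimethyl acetal would give the enaminone F4, which should close to the chromone F5 in warm acetic acid. Separately, commercial 2-bromo-5-methoxyphenol would be converted into its MOM ether, 1-bromo-4-methoxy-2-(methoxymethoxy)benzene F6, and this by palladium-catalysed borylation with B2(OH)4 (KOAc, EtOH) into [4-methoxy-2-(methoxymethoxy)phenyl]boronic acid F7. Asymmetric conjugate addition of F7 to F5 (Pd(OCOCF3)2, tert-butyl-PyOx ligand, the enantiomer chosen for the 2S product) would give 36.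

2. Step 7. Lithiation may occur between the carbamate and the methoxy group instead of between the carbamate and the OMOM group, or the lithiated carbamate may undergo anionic ortho-Fries rearrangement before it is trapped. Fallback, from 10 back to 16: the iodine would be placed before the two phenols are told apart. Iodination of 10 at the position between the two hydroxyl groups (I2, NaHCO3, H2O, 0 °C) would give 2-iodo-5-methoxybenzene-1,3-diol F8. Monocarbamoylation with isopropyl isocyanate would give 3-hydroxy-2-iodo-5-methoxyphenyl N-(propan-2-yl)carbamate F9, and MOM protection as in step 6 would give 16.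

3. Step 16. Under protic acid the freed 7-hydroxy group may add to the protonated isopropenyl alkene to form a chroman ring, or the alkenes may be hydrated. Fallback, from 36 to 37: a non-protic acetal exchange with Me3SiOTf and 2,2'-bipyridyl in MeCN at 0 °C would convert both aryl MOM ethers into the bis(trimethylsilyl) ether F10, which is hydrolysed with water at neutral pH to 37.

**Further compounds**

F1 | step 15 | 2-acetyl-3-methoxy-5-(methoxymethoxy)-6-[(2R)-5-methyl-2-(prop-1-en-2-yl)hex-4-en-1-yl]phenyl N-(tert-butyldimethylsilyl)-N-(propan-2-yl)carbamate | C=C(C)[C@H](CC=C(C)C)Cc1c(OCOC)cc(OC)c(C(C)=O)c1OC(=O)N(C(C)C)[Si](C)(C)C(C)(C)C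
F2 | step 15 | 2-acetyl-3-methoxy-5-(methoxymethoxy)-6-[(2R)-5-methyl-2-(prop-1-en-2-yl)hex-4-en-1-yl]phenyl N-(propan-2-yl)carbamate | C=C(C)[C@H](CC=C(C)C)Cc1c(OCOC)cc(OC)c(C(C)=O)c1OC(=O)NC(C)C
F3 | step 15 | 1-{2-hydroxy-6-methoxy-4-(methoxymethoxy)-3-[(2R)-5-methyl-2-(prop-1-en-2-yl)hex-4-en-1-yl]phenyl}ethan-1-one | C=C(C)[C@H](CC=C(C)C)Cc1c(OCOC)cc(OC)c(C(C)=O)c1O
F4 | step 15 | (2E)-3-(dimethylamino)-1-{2-hydroxy-6-methoxy-4-(methoxymethoxy)-3-[(2R)-5-methyl-2-(prop-1-en-2-yl)hex-4-en-1-yl]phenyl}prop-2-en-1-one | C=C(C)[C@H](CC=C(C)C)Cc1c(OCOC)cc(OC)c(C(=O)/C=C/N(C)C)c1O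
F5 | step 15 | 5-methoxy-7-(methoxymethoxy)-8-[(2R)-5-methyl-2-(prop-1-en-2-yl)hex-4-en-1-yl]-4H-chromen-4-one | C=C(C)[C@H](CC=C(C)C)Cc1c(OCOC)cc(OC)c2c1OC=CC2=O
F6 | step 15 | 1-bromo-4-methoxy-2-(methoxymethoxy)benzene | COCOc1cc(OC)ccc1Br
F7 | step 15 | [4-methoxy-2-(methoxymethoxy)phenyl]boronic acid | COCOc1cc(OC)ccc1B(O)O
F8 | step 7 | 2-iodo-5-methoxybenzene-1,3-diol | COc1cc(O)c(I)c(O)c1
F9 | step 7 | 3-hydroxy-2-iodo-5-methoxyphenyl N-(propan-2-yl)carbamate | COc1cc(O)c(I)c(OC(=O)NC(C)C)c1
F10 | step 16 | (2S)-5-methoxy-2-{4-methoxy-2-[(trimethylsilyl)oxy]phenyl}-8-[(2R)-5-methyl-2-(prop-1-en-2-yl)hex-4-en-1-yl]-7-[(trimethylsilyl)oxy]-2,3-dihydro-4H-chromen-4-one | C=C(C)[C@H](CC=C(C)C)Cc1c(O[Si](C)(C)C)cc(OC)c2c1O[C@H](c1ccc(OC)cc1O[Si](C)(C)C)CC2=O
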